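All runs are simulated with made-up constants; the scatter is artificial.

In the summer run the target moves far less than the starting material between 1.00 h and 3.00 h: [target] goes from 10.2% to 9.5%, while [starting material] drops from 76.2% to 39.8%. Starting material and reagent react with a free catalyst in closed, stirred flasks at constant temperature, and the new flasks differ in catalyst loading.

| setting | dusk | summer | autumn | grey | ochre | blue | amber |
|---|---|---|---|---|---|---|---|
| starting material | 0.020 M | 0.020 M | 0.020 M | 0.020 M | 0.020 M | 0.020 M | 0.020 M |
| reagent | 2.5 equiv | 2.5 equiv | 2.5 equiv | 2.50 equiv | 2.50 equiv | 2.50 equiv | 2.50 equiv |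
| free catalyst | 0.044 mol% | 0.3 mol% | 1.2 mol% | 0.06 mol% | 0.15 mol% | 0.5 mol% | 1.5 mol% |
| remark | run made earlier | run made earlier | run made earlier |  |  |  |  |
| time |  |  |  | 4.0 h | 4.0 h | 4.0 h | 4.0 h |

| run | time / h | target / % | starting material / % |
|---|---|---|---|
| dusk | 0.250 | 1.5 | 98.9 |
| dusk | 0.500 | 0.4 | 97.7 |
| dusk | 1.33 | 1.5 | 95.0 |
| dusk | 3.00 | 2.5 | 88.8 |
| summer | 0.333 | 5.8 | 91.3 |
| summer | 1.00 | 10.2 | 76.2 |
| summer | 2.00 | 9.7 | 55.3 |
| summer | 3.00 | 9.5 | 39.8 |
| autumn | 0.333 | 22.2 | 66.4 |
| autumn | 1.00 | 25.8 | 28.5 |
| autumn | 2.00 | 13.4 | 5.1 |
| autumn | 3.00 | 6.4 | 0.5 |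

(each reading ± 0.5 percentage points)

- "hardly changes" means that all values lie within two and a half points (for a concentration: within two and a half percent of the largest)

* amount of target at the end, in percent of the starting material charged for grey, ochre, blue, amber, in this order
* the shape of the row from first to last (falls, then rises / rises, then falls / falls all the way / hardly changes / rises all the way)

The summer target, holding near one level while material streams through it, behaves like a steady-state intermediate. I assume that the reacted starting material passes through the target. My measure is the lag, [target] on such a stretch divided by the rate at which starting material disappears, in the summer readings 0.533 h.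

The zero of my scale is the autumn flask at 3.00 h: it has 0.5% of starting material left to feed the target and still shows 6.4% of target, a share of 6.43% of what reacted. That reading is still falling, so I take it as a ceiling on the residue.

I bracket blue. The summer decay constant, 0.325 h⁻¹, scaled by loading gives 0.541 h⁻¹, which leaves 11.5% of the starting material at 4.0 h. From below, the lag times the rate at that moment gives 3.31% of target. The level trails a falling supply, so I divide by one minus 0.288, which tightens this to 4.65%. From above, I add the full residue on what has reacted and reach 10.3%.

The forecast gives 3.2%, 6%, 6.8% and 2.2%, a row that rises, then falls, on the ground that the target “disappears at about 1 /h regardless of catalyst loading”. Its blue value lies above my lower bound and below my upper one.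

The flasks give 2.80%, 5.74%, 7.65% and 4.32%, a row that rises, then falls.

    reagent + catalyst intermediate A → catalyst intermediate B (k = 47.5 M⁻¹ min⁻¹)
    catalyst intermediate B → free catalyst + target (k = 251 min⁻¹)
    target ⇌ isomer of the product (K = 23.0, k = 0.0367 min⁻¹)
    starting material + free catalyst ⇌ catalyst intermediate A (K = 110 M⁻¹, k = 1130 M⁻¹ min⁻¹)

In grey, the loss of target to the isomer of the product has, by its forward rate alone, a half-life of 0.31 h, short against the 4.0 h of the flask. Blue ends 3 percentage points above my lower bound. In grey, starting material falls by 0.0482 h⁻¹ of the charge over the second half of the time, so the lag gives 2.57% of target, and the flask holds 2.80% at 4.00 h.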